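## Retrosynthetic overview

1. Target ⇐ 7'-O-benzyl ether ⇐ anti-dihydroxylation of a C6=C7 alkene ⇐ sulfoxide syn-elimination of a C7-sulfinyl adduct; the C5 aryl ether is carried from the start.
2. Key disconnection: C5–C6 and C7–C8 together, by photoenolization/[4+2] cycloaddition of a 2-formyl-3-(aryloxymethyl)-γ-pyranone with (S)-p-tolyl vinyl sulfoxide, a chiral acetylene equivalent whose chirality comes from menthol via sulfur.
3. Enabling feature: the C4a=C8a bond of the weakly aromatic γ-pyranone ring (O1–C2–C3–C4–C4a–C8a) carries C5H2–OAr and C8H=O on adjacent carbons. A 1,5-H shift from C5 to the excited C8=O gives the o-quinodimethane C5=C4a–C8a=C8, and cycloaddition restores the pyranone.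
4. Aldehyde ⇐ sp3–sp2 Suzuki coupling of a pyranonyl enol triflate (from O-benzyl kojic acid by Wittig, hydrogenation, ortho-hydroxymethylation) with the aryloxymethyltrifluoroborate of a 6-hydroxychromone (Claisen condensation/cyclodehydration).
5. Ring order: γ-pyranone (purchased), chromone ring (step 7), carbocycle C5–C8 last (step 12).

Key step: step 12

Remark on the chemistry: compound 3 is carried on as an E/Z mixture (E drawn) because both isomers give 4; the sense of induction in step 12 is the one predicted by the chelate model, and if it proved opposite the (R)-sulfoxide from (−)-menthyl (S)-p-toluenesulfinate would be used.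

## Route

Step 1
Reactants: 1 5-(benzyloxy)-2-(hydroxymethyl)-4H-pyran-4-one
Product: 2 5-(benzyloxy)-4-oxo-4H-pyran-2-carbaldehyde
Conditions: activated MnO2 (10 equiv), CHCl3, reflux
Reagents that add atoms: none
Why: MnO2 oxidation of an allylic-type primary alcohol (the CH2OH sits on the enol-ether C=C of the pyranone) should stop at the aldehyde and leave the benzyl ether untouched.

Step 2
Reactants: 2 5-(benzyloxy)-4-oxo-4H-pyran-2-carbaldehyde
Product: 3 5-(benzyloxy)-2-(2-phenylethenyl)-4H-pyran-4-one (E/Z mixture; E drawn)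
Conditions: BnPPh3Cl, KOtBu, THF, 0 °C → rt
Reagents that add atoms: benzyltriphenylphosphonium chloride, [Cl-].c1ccc(C[P+](c2ccccc2)(c2ccccc2)c2ccccc2)cc1
Why: Wittig olefination with a semi-stabilized ylide should be efficient on this non-enolizable aldehyde, and the alkene geometry is irrelevant because the double bond is hydrogenated next.

Step 3
Reactants: 3 5-(benzyloxy)-2-(2-phenylethenyl)-4H-pyran-4-one
Product: 4 5-hydroxy-2-(2-phenylethyl)-4H-pyran-4-one
Conditions: H2 (1 atm), 10% Pd/C, EtOAc/MeOH, rt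
Reagents that add atoms: none
Why: catalytic hydrogenation should saturate the styryl C=C and hydrogenolyse the benzyl ether in one operation, the vinylogous-ester pyranone ring being reduced much more slowly.

Step 4
Reactants: 4 5-hydroxy-2-(2-phenylethyl)-4H-pyran-4-one
Product: 5 3-hydroxy-2-(hydroxymethyl)-6-(2-phenylethyl)-4H-pyran-4-one
Conditions: 37% aq. HCHO, NaOH (1.1 equiv), H2O/MeOH, rt; then HCl to pH 3
Reagents that add atoms: formaldehyde, C=O
Why: aldol-type ortho-hydroxymethylation of the enolate of a 3-hydroxy-4-pyranone (as with kojic acid and allomaltol) should occur only at the carbon next to the enolic OH.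

Step 5
Reactants: 5 3-hydroxy-2-(hydroxymethyl)-6-(2-phenylethyl)-4H-pyran-4-one
Product: 6 2-(hydroxymethyl)-4-oxo-6-(2-phenylethyl)-4H-pyran-3-yl trifluoromethanesulfonate
Conditions: PhNTf2 (1.05 equiv), Et3N, CH2Cl2, 0 °C → rt
Reagents that add atoms: N-phenylbis(trifluoromethanesulfonimide), O=S(=O)(N(c1ccccc1)S(=O)(=O)C(F)(F)F)C(F)(F)F
Why: the mild triflyl donor should sulfonylate the acidic enolic hydroxyl (as its ammonium enolate) much faster than the neutral primary alcohol.

Step 6
Reactants: 7 1-(2,4,5-trihydroxyphenyl)ethan-1-one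
Product: 8 1-[4-(benzyloxy)-2,5-dihydroxyphenyl]ethan-1-one
Conditions: BnBr (1.0 equiv), NaHCO3, DMF, rt, Ar
Reagents that add atoms: benzyl bromide, BrCc1ccccc1
Why: Williamson etherification with a weak base should select the most acidic phenol, the 4'-OH para to the acetyl group, since the 2'-OH is hydrogen-bonded to the carbonyl and the 5'-OH is the least acidic.

Step 7
Reactants: 8 1-[4-(benzyloxy)-2,5-dihydroxyphenyl]ethan-1-one; 9 ethyl 3-phenylpropanoate
Product: 11 7-(benzyloxy)-6-hydroxy-2-(2-phenylethyl)-4H-chromen-4-one, via 1,3-diketone 10 (not isolated)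
Conditions: NaH (5 equiv), THF, reflux; then cat. conc. HCl, MeOH, reflux
Reagents that add atoms: none
Why: crossed Claisen condensation of the acetophenone enolate (phenols masked as phenoxides) with the ester, then acid-catalysed cyclodehydration through the 2'-OH, is the standard construction of 2-substituted chromones.

Step 8
Reactants: 11 7-(benzyloxy)-6-hydroxy-2-(2-phenylethyl)-4H-chromen-4-one; 12 potassium (bromomethyl)trifluoroborate
Product: 13 potassium ({[7-(benzyloxy)-4-oxo-2-(2-phenylethyl)-4H-chromen-6-yl]oxy}methyl)trifluoroborate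
Conditions: K2CO3 (2 equiv), DMF, 80 °C
Reagents that add atoms: none
Why: SN2 displacement of bromide from the bromomethyltrifluoroborate by the only free phenoxide (Williamson-type) should fix the future ether oxygen at chromone O6.

Step 9
Reactants: 6 2-(hydroxymethyl)-4-oxo-6-(2-phenylethyl)-4H-pyran-3-yl trifluoromethanesulfonate; 13 potassium ({[7-(benzyloxy)-4-oxo-2-(2-phenylethyl)-4H-chromen-6-yl]oxy}methyl)trifluoroborate
Product: 14 7-(benzyloxy)-6-{[2-(hydroxymethyl)-4-oxo-6-(2-phenylethyl)-4H-pyran-3-yl]methoxy}-2-(2-phenylethyl)-4H-chromen-4-one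
Conditions: Pd(OAc)2 (5 mol%), RuPhos (10 mol%), K2CO3 (3 equiv), toluene/H2O 10:1, 85 °C
Reagents that add atoms: none
Why: Suzuki–Miyaura sp3–sp2 coupling of an alkoxymethyl-type trifluoroborate with an electron-poor enol triflate should work because oxidative addition is fast and the transferred CH2–O group has no β-hydrogen.

Step 10
Reactants: 14 7-(benzyloxy)-6-{[2-(hydroxymethyl)-4-oxo-6-(2-phenylethyl)-4H-pyran-3-yl]methoxy}-2-(2-phenylethyl)-4H-chromen-4-one
Product: 15 3-({[7-(benzyloxy)-4-oxo-2-(2-phenylethyl)-4H-chromen-6-yl]oxy}methyl)-4-oxo-6-(2-phenylethyl)-4H-pyran-2-carbaldehyde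
Conditions: activated MnO2 (10 equiv), CH2Cl2, rt, dark
Reagents that add atoms: none
Why: as in step 1, MnO2 should oxidize the allylic-type primary alcohol selectively to the aldehyde without touching ethers or chromone.

Step 11
Reactants: 16 (1S,2R,5S)-(+)-menthyl (R)-4-methylbenzenesulfinate; 17 vinylmagnesium bromide
Product: 18 (S)-1-(ethenesulfinyl)-4-methylbenzene ((S)-p-tolyl vinyl sulfoxide)
Conditions: THF/toluene, −40 → 0 °C; aq. NH4Cl
Reagents that add atoms: none
Why: substitution at sulfur of a menthyl sulfinate by a Grignard reagent proceeds with inversion, so the (R)-sulfinate should give the (S)-sulfoxide as a single enantiomer.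

Step 12
Reactants: 15 3-({[7-(benzyloxy)-4-oxo-2-(2-phenylethyl)-4H-chromen-6-yl]oxy}methyl)-4-oxo-6-(2-phenylethyl)-4H-pyran-2-carbaldehyde; 18 (S)-p-tolyl vinyl sulfoxide
Product: 20 (5R,7S,8R)-5-{[7-(benzyloxy)-4-oxo-2-(2-phenylethyl)-4H-chromen-6-yl]oxy}-8-hydroxy-7-[(S)-4-methylbenzenesulfinyl]-2-(2-phenylethyl)-5,6,7,8-tetrahydro-4H-chromen-4-one, via hydroxy-o-quinodimethane photoenol 19 (not isolated)
Conditions: Ti(OiPr)4 (3 equiv), 18 (2.5 equiv), toluene (0.02 M), 365 nm LED, rt, Ar; aq. Rochelle salt work-up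
Reagents that add atoms: none
Why: Proposed new method: n→π* excitation of the C8 aldehyde should cause a 1,5-hydrogen shift from the C5 methylene across the C4a=C8a bond to give the hydroxy-o-quinodimethane 19 with both oxygens outward, which Ti(OiPr)4 holds as a titanium dienolate; the closest known reaction type is the titanium-mediated photoenolization/Diels–Alder reaction of 2-alkylbenzaldehydes with coordinating dienophiles, here extended to a 3-alkyl-2-formyl-γ-pyranone and a vinyl sulfoxide. The carbocycle C4a–C5–C6–C7–C8–C8a closes by an intermolecular endo [4π+2π] cycloaddition (in the limit a vinylogous Michael addition at C5 followed by aldol closure at C8) that forms C5–C6 and C7–C8 and restores the pyranone. C5 and C8 come out cis because both termini of the diene carry their oxygen outward and react suprafacially, and C7 is fixed by the O–Ti–O=S bridge between the dienolate oxygen and the sulfinyl oxygen, which puts sulfur next to C8 and endo. The absolute sense is controlled by the sulfur stereocentre: within the chelate the p-tolyl group has to point away from the diene, so the (S)-sulfoxide should be delivered to the face that gives (5R,8R). The step needs regio-, endo- and face-selectivity, all of which depend on this one chelate, and it needs the uncatalysed pathway to be slow, which the poor dienophilicity of an unactivated vinyl sulfoxide secures. The C7 centre is only a relay, since it is removed in step 13.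

Step 13
Reactants: 20 (5R,7S,8R)-C7-sulfinyl adduct
Product: 21 (5R,8S)-5-{[7-(benzyloxy)-4-oxo-2-(2-phenylethyl)-4H-chromen-6-yl]oxy}-8-hydroxy-2-(2-phenylethyl)-5,8-dihydro-4H-chromen-4-one
Conditions: toluene, solid NaHCO3, 100 °C, Ar
Reagents that add atoms: none
Why: thermal sulfoxide syn-elimination (Ei) should give only the C6=C7 alkene, because sulfur at C7 is cis to the C8 hydroxyl and the only syn β-hydrogen is therefore at C6; C5 and C8 are not touched.

Step 14
Reactants: 21 (5R,8S)-5-aryloxy-8-hydroxy-5,8-dihydrochromone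
Product: 22 (5S,6S,7R,8S)-5-{[7-(benzyloxy)-4-oxo-2-(2-phenylethyl)-4H-chromen-6-yl]oxy}-6,7,8-trihydroxy-2-(2-phenylethyl)-5,6,7,8-tetrahydro-4H-chromen-4-one
Conditions: OsO4 (5 mol%), NMO (1.5 equiv), acetone/H2O 4:1, 0 °C → rt
Reagents that add atoms: osmium tetroxide, O=[Os](=O)(=O)=O; N-methylmorpholine N-oxide, C[N+]1([O-])CCOCC1; water, O
Why: catalytic osmylation should attack the only isolated alkene from the face opposite the two cis-disposed allylic C–O bonds at C5 and C8 (anti rule for allylic oxygen), which sets C6 and C7 as a cis-diol trans to both neighbours.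

Step 15
Reactants: 22 7'-O-benzyl ether of the target
Product: 23 (5S,6S,7R,8S)-6,7,8-trihydroxy-5-{[7-hydroxy-4-oxo-2-(2-phenylethyl)-4H-chromen-6-yl]oxy}-2-(2-phenylethyl)-5,6,7,8-tetrahydro-4H-chromen-4-one (CNP0248258.1)
Conditions: H2 (1 atm), 10% Pd/C, EtOAc/MeOH, rt, stopped at full conversion
Reagents that add atoms: none
Why: hydrogenolysis of the aryl benzyl ether should be much faster than reduction of the chromone C=C bonds or cleavage of the C5–O bond, which is not benzylic to a carbocyclic arene.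

## Compound list

1 | 5-(benzyloxy)-2-(hydroxymethyl)-4H-pyran-4-one | OCc1cc(=O)c(OCc2ccccc2)co1 | starting material
2 | 5-(benzyloxy)-4-oxo-4H-pyran-2-carbaldehyde | O=Cc1cc(=O)c(OCc2ccccc2)co1 | intermediate
3 | 5-(benzyloxy)-2-[(E)-2-phenylethenyl]-4H-pyran-4-one (E/Z mixture, E drawn) | O=c1cc(/C=C/c2ccccc2)occ1OCc1ccccc1 | intermediate
4 | 5-hydroxy-2-(2-phenylethyl)-4H-pyran-4-one | O=c1cc(CCc2ccccc2)occ1O | intermediate
5 | 3-hydroxy-2-(hydroxymethyl)-6-(2-phenylethyl)-4H-pyran-4-one | O=c1cc(CCc2ccccc2)oc(CO)c1O | intermediate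
6 | 2-(hydroxymethyl)-4-oxo-6-(2-phenylethyl)-4H-pyran-3-yl trifluoromethanesulfonate | O=c1cc(CCc2ccccc2)oc(CO)c1OS(=O)(=O)C(F)(F)F | intermediate
7 | 1-(2,4,5-trihydroxyphenyl)ethan-1-one | CC(=O)c1cc(O)c(O)cc1O | starting material
8 | 1-[4-(benzyloxy)-2,5-dihydroxyphenyl]ethan-1-one | CC(=O)c1cc(O)c(OCc2ccccc2)cc1O | intermediate
9 | ethyl 3-phenylpropanoate | CCOC(=O)CCc1ccccc1 | starting material
10 | 1-[4-(benzyloxy)-2,5-dihydroxyphenyl]-5-phenylpentane-1,3-dione | O=C(CC(=O)CCc1ccccc1)c1cc(O)c(OCc2ccccc2)cc1O | intermediate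
11 | 7-(benzyloxy)-6-hydroxy-2-(2-phenylethyl)-4H-chromen-4-one | O=c1cc(CCc2ccccc2)oc2cc(OCc3ccccc3)c(O)cc12 | intermediate
12 | potassium (bromomethyl)trifluoroborate | [K+].F[B-](F)(F)CBr | starting material
13 | potassium ({[7-(benzyloxy)-4-oxo-2-(2-phenylethyl)-4H-chromen-6-yl]oxy}methyl)trifluoroborate | [K+].F[B-](F)(F)COc1cc2c(=O)cc(CCc3ccccc3)oc2cc1OCc1ccccc1 | intermediate
14 | 7-(benzyloxy)-6-{[2-(hydroxymethyl)-4-oxo-6-(2-phenylethyl)-4H-pyran-3-yl]methoxy}-2-(2-phenylethyl)-4H-chromen-4-one | OCc1oc(CCc2ccccc2)cc(=O)c1COc1cc2c(=O)cc(CCc3ccccc3)oc2cc1OCc1ccccc1 | intermediate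
15 | 3-({[7-(benzyloxy)-4-oxo-2-(2-phenylethyl)-4H-chromen-6-yl]oxy}methyl)-4-oxo-6-(2-phenylethyl)-4H-pyran-2-carbaldehyde | O=Cc1oc(CCc2ccccc2)cc(=O)c1COc1cc2c(=O)cc(CCc3ccccc3)oc2cc1OCc1ccccc1 | intermediate
16 | (1S,2R,5S)-(+)-menthyl (R)-4-methylbenzenesulfinate | CC(C)[C@H]1CC[C@H](C)C[C@@H]1O[S@@](=O)c1ccc(C)cc1 | starting material
17 | vinylmagnesium bromide | C=C[Mg]Br | starting material
18 | (S)-1-(ethenesulfinyl)-4-methylbenzene ((S)-p-tolyl vinyl sulfoxide) | C=C[S@](=O)c1ccc(C)cc1 | intermediate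
19 | photoenol: 3-[(aryloxy)methylidene]-2-(hydroxymethylidene)-6-(2-phenylethyl)-2,3-dihydro-4H-pyran-4-one, both exocyclic C–O bonds pointing away from the diene interior (Z,Z by the sequence rule); present as its titanium dienolate | O/C=C1\OC(CCc2ccccc2)=CC(=O)/C1=C\Oc1cc2c(=O)cc(CCc3ccccc3)oc2cc1OCc1ccccc1 | intermediate
20 | (5R,7S,8R)-5-{[7-(benzyloxy)-4-oxo-2-(2-phenylethyl)-4H-chromen-6-yl]oxy}-8-hydroxy-7-[(S)-4-methylbenzenesulfinyl]-2-(2-phenylethyl)-5,6,7,8-tetrahydro-4H-chromen-4-one | O=c1cc(CCc2ccccc2)oc2c1[C@H](Oc1cc3c(=O)cc(CCc4ccccc4)oc3cc1OCc1ccccc1)C[C@H]([S@](=O)c1ccc(C)cc1)[C@@H]2O | intermediate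
21 | (5R,8S)-5-{[7-(benzyloxy)-4-oxo-2-(2-phenylethyl)-4H-chromen-6-yl]oxy}-8-hydroxy-2-(2-phenylethyl)-5,8-dihydro-4H-chromen-4-one | O=c1cc(CCc2ccccc2)oc2c1[C@H](Oc1cc3c(=O)cc(CCc4ccccc4)oc3cc1OCc1ccccc1)C=C[C@@H]2O | intermediate
22 | (5S,6S,7R,8S)-5-{[7-(benzyloxy)-4-oxo-2-(2-phenylethyl)-4H-chromen-6-yl]oxy}-6,7,8-trihydroxy-2-(2-phenylethyl)-5,6,7,8-tetrahydro-4H-chromen-4-one | O=c1cc(CCc2ccccc2)oc2c1[C@H](Oc1cc3c(=O)cc(CCc4ccccc4)oc3cc1OCc1ccccc1)[C@@H](O)[C@@H](O)[C@@H]2O | intermediate
23 | (5S,6S,7R,8S)-6,7,8-trihydroxy-5-{[7-hydroxy-4-oxo-2-(2-phenylethyl)-4H-chromen-6-yl]oxy}-2-(2-phenylethyl)-5,6,7,8-tetrahydro-4H-chromen-4-one (CNP0248258.1) | O=c1cc(CCc2ccccc2)oc2c1[C@H](Oc1cc3c(=O)cc(CCc4ccccc4)oc3cc1O)[C@@H](O)[C@@H](O)[C@@H]2O | target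

## Step count and risks

Total step count: 15. Longest linear sequence: 11 steps (1–5, 9, 10, 12–15).

Steps most likely to fail:

1. Step 12 (Proposed new method). The photoenol may re-ketonize faster than it is trapped, the two pyranone chromophores may undergo competing photochemistry, or face control may be lost if the sulfinyl oxygen does not bind titanium. The fallback uses known reaction types and no light, and sets out from 15. Soft enolization with TBSOTf/Et3N (CH2Cl2, −78 → 0 °C) should give the silyl dienol ether F1, a 1-silyloxy diene of the same quinodimethane type. Thermal Diels–Alder reaction with p-tolyl vinyl sulfoxide F9 of the appropriate hand (toluene, 40–60 °C), with chromatographic removal of the minor facial diastereomer, should give the silyl ether F2. HF·pyridine (THF, 0 °C) gives the alcohol F10, and elimination as in step 13 comes back to the route at 21.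

2. Step 13. At 100 °C, or under the sulfenic acid that is released, the C5 aryloxy group may be lost with aromatization of the carbocycle. The fallback is a low-temperature reductive route with the enantiomers separated afterwards, and sets out from 15. The photoenol is trapped without titanium by the much more reactive (E)-1,2-bis(phenylsulfonyl)ethene (365 nm, toluene, rt) to give the racemic bis-sulfone F3. Buffered sodium amalgam (6% Na/Hg, NaH2PO4, MeOH/THF, −20 °C) should remove both sulfonyl groups and give the racemic dienol, that is 21 together with its enantiomer F4. Kinetic resolution with immobilized Candida antarctica lipase B and vinyl acetate (MTBE, rt) is expected, by the usual empirical rule for secondary alcohols, to acetylate the (8R)-enantiomer to the acetate F5 and leave 21, where the fallback comes back to the route.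

3. Step 9. Transmetalation of the sp3 trifluoroborate may be slow, so that hydrolysis of the enol triflate or protodeboronation takes over. The fallback sets out from 6. Silylation (TBSCl, imidazole, DMF) gives the silyl ether F6. Stille coupling with (tributylstannyl)methanol (Pd(PPh3)4, LiCl, dioxane, 90 °C) gives the hydroxymethyl pyranone F7. Mitsunobu etherification with phenol 11 (PPh3, DIAD, THF, 0 °C → rt) gives the aryl ether F8. TBAF/AcOH (THF, 0 °C) comes back to the route at 14.

## Further compounds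

F1 | step 12 | tert-butyldimethylsilyl dienol ether of 15 (O-silylated quinodimethane, both exocyclic C–O bonds outward) | CC(C)(C)[Si](C)(C)O/C=C1\OC(CCc2ccccc2)=CC(=O)/C1=C\Oc1cc2c(=O)cc(CCc3ccccc3)oc2cc1OCc1ccccc1
F2 | step 12 | 8-O-tert-butyldimethylsilyl ether of F10 | O=c1cc(CCc2ccccc2)oc2c1[C@H](Oc1cc3c(=O)cc(CCc4ccccc4)oc3cc1OCc1ccccc1)C[C@H](S(=O)c1ccc(C)cc1)[C@@H]2O[Si](C)(C)C(C)(C)C
F3 | step 13 | racemic 5,8-cis-5-aryloxy-8-hydroxy-6,7-trans-bis(phenylsulfonyl)-5,6,7,8-tetrahydrochromone (one enantiomer drawn) | O=c1cc(CCc2ccccc2)oc2c1[C@H](Oc1cc3c(=O)cc(CCc4ccccc4)oc3cc1OCc1ccccc1)[C@@H](S(=O)(=O)c1ccccc1)[C@H](S(=O)(=O)c1ccccc1)[C@@H]2O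
F4 | step 13 | (5S,8R)-enantiomer of 21 | O=c1cc(CCc2ccccc2)oc2c1[C@@H](Oc1cc3c(=O)cc(CCc4ccccc4)oc3cc1OCc1ccccc1)C=C[C@H]2O
F5 | step 13 | 8-O-acetate of the (5S,8R)-enantiomer of 21 | O=c1cc(CCc2ccccc2)oc2c1[C@@H](Oc1cc3c(=O)cc(CCc4ccccc4)oc3cc1OCc1ccccc1)C=C[C@H]2OC(C)=O
F6 | step 9 | 2-{[(tert-butyldimethylsilyl)oxy]methyl}-4-oxo-6-(2-phenylethyl)-4H-pyran-3-yl trifluoromethanesulfonate | O=c1cc(CCc2ccccc2)oc(CO[Si](C)(C)C(C)(C)C)c1OS(=O)(=O)C(F)(F)F
F7 | step 9 | 2-{[(tert-butyldimethylsilyl)oxy]methyl}-3-(hydroxymethyl)-6-(2-phenylethyl)-4H-pyran-4-one | O=c1cc(CCc2ccccc2)oc(CO[Si](C)(C)C(C)(C)C)c1CO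
F8 | step 9 | tert-butyldimethylsilyl ether of 14 | CC(C)(C)[Si](C)(C)OCc1oc(CCc2ccccc2)cc(=O)c1COc1cc2c(=O)cc(CCc3ccccc3)oc2cc1OCc1ccccc1
F9 | step 12 | p-tolyl vinyl sulfoxide as a single enantiomer, made from the corresponding menthyl p-toluenesulfinate and 17 (configuration at sulfur not encoded in the SMILES of F2, F9 and F10) | C=CS(=O)c1ccc(C)cc1
F10 | step 12 | (5R,7S,8R)-5-aryloxy-8-hydroxy-7-(4-methylbenzenesulfinyl)-2-(2-phenylethyl)-5,6,7,8-tetrahydrochromone | O=c1cc(CCc2ccccc2)oc2c1[C@H](Oc1cc3c(=O)cc(CCc4ccccc4)oc3cc1OCc1ccccc1)C[C@H](S(=O)c1ccc(C)cc1)[C@@H]2O
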